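As the process chemist on this run, I want to know whether the way of charging changes how the product divides between target and its isomer.

the same everywhere: free catalyst 4 mol%

| flask | substrate | reagent | time | remark |
|---|---|---|---|---|
| midnight | 0.50 M (fed, over 4.80 d) | 1.50 equiv | 6.0 d | all but substrate at the start; substrate goes in evenly over 4.80 d, the run ends at 6.0 d |
| summer | 0.50 M | 1.50 equiv | 6.0 d | a closed flask charged with all of it at once and left for 6.0 d |
| dusk | 0.50 M | 1.50 equiv (fed, over 4.80 d) | 6.0 d | a stirred flask in which reagent is dosed at a steady rate over 4.80 d without added volume, worked up at 6.0 d |
| winter | 0.50 M | 1.50 equiv |  | a single well-mixed tank run continuously and read at steady state, 6.0 d in it on average |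

    catalyst intermediate A + catalyst intermediate A ⇌ resting dimer (K1 = 29.1 M⁻¹, k1 = 21.3 M⁻¹ h⁻¹)
    catalyst intermediate D → free catalyst + target (k2 = 1.55 h⁻¹)
    substrate + catalyst intermediate B → catalyst intermediate C (k3 = 1.34 M⁻¹ h⁻¹)
    reagent + free catalyst → catalyst intermediate A (k4 = 5.56 M⁻¹ h⁻¹)
    target ⇌ isomer of the product (K5 = 0.320, k5 = 0.0413 h⁻¹)
    catalyst intermediate A ⇌ catalyst intermediate B (K6 = 1.2, k6 = 1.51 h⁻¹)
    catalyst intermediate C ⇌ catalyst intermediate D (K7 = 1.4, k7 = 6.86 h⁻¹)

- for a step with 2 of a species take k times the square, and two of it per event
- the stated concentrations are those of everything mixed, before any reaction; amounts are the same in each set-up
- the feed brings no volume worth counting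
- run time (midnight): 6.0 d

1. the set-up with the highest share of target in all that became target or isomer of the product, at the outlet or at the end ("none" if the first two lie within 2 percentage points) (midnight / summer / dusk / winter / none)
2. share of target in all that became target or isomer of the product, at the outlet or at the end, midnight
3. share of target in all that became target or isomer of the product, at the outlet or at the end, summer
4. share of target in all that became target or isomer of the product, at the outlet or at the end, dusk
5. share of target in all that became target or isomer of the product, at the outlet or at the end, winter

My first question is whether the pair has time to equilibrate. Target and isomer relax towards each other with a time of 5.87 h, the inverse of the forward and backward rate constants added, and that is shorter than the 6.0 d of the run. So I expect thermodynamic control, with a target share near 75.8%, which is one over one plus the equilibrium constant of step 5.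

The second question is how far above that share the flasks stand, since all product is born as target and the youngest part has not yet relaxed. A balance on the isomer gives, to first order, an excess of target equal to the relative growth rate of the product pool times a constant of the pair. That constant is 1.42 h; I call it the lag, the equilibrium share of isomer times the relaxation time.

The third question is what growth rate each set-up has. In the winter tank the pool is renewed once per residence time, so the excess is 0.99 percentage points and the share is 76.8%. A closed flask whose pool slows down grows more slowly than one over its age, so summer should stand below the tank. A pool growing with the square of time has, at the end of the run, twice the tank's rate, which I take as my estimate of the ceiling for the fed flasks. A flask at that ceiling stands 0.99 points above the tank, less than the margin of 2 points, so I commit to no winner.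

The forecast gives none, with midnight 77%, summer 76.3%, dusk 76.4% and winter 76.7%, on the ground that “every set-up sits close to the 75.8% equilibrium share”.

The simulation gives none, with midnight 77.0%, summer 76.4%, dusk 76.5% and winter 76.7%.

The way back from isomer to target is what holds the summer share up: without it, summer ends at 12.2% instead of 76.4%. With that return running, the lag gives the excess above the equilibrium share. At the end of summer, catalyst intermediate D stands at 4.73% of the catalyst charged and feeds the pool at a relative rate of 0.00418 h⁻¹, which reckons to 76.4% against 76.4%. The neighbour flask charged with 0.12 M of substrate has catalyst intermediate D at 3.08%, reckons to 76.6% and stands at 76.6%.

The numbers of this flask belong to no real substance; the rest is arithmetic.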